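**Retrosynthetic overview**

- The route rests on the 1,2,3,4-tetrasubstituted benzene ring of the indane (C3a, C4–C7, C7a; C1 is the aryl-bearing methine, C2 the isopropylidene carbon, C3 the CH2), with OH on C6 and CHO on C7 beside ring-fusion carbon C7a. The C7 aldehyde and C6 phenol are traced back to a benzoxaborole (C6–B–O–CH2–C7).
- The benzoxaborole comes from an intramolecular [2+2+2] of a triyne assembled in the flask from a 1,6-diynol and an ethynylboronate through a B–O bond. This forms C3a–C7a, C4–C5 and C6–C7 and closes the benzene, cyclopentane and temporary oxaborole rings together.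
- The diynol comes from an allylic bromide and ethynyltrimethylsilane. The C2=CMe2 unit comes from an acrylate ester (two methyl additions, then allylic transposition). C1 is set by amine-catalysed enantioselective SN2' alkynylation of a Morita–Baylis–Hillman fluoride.
- The Morita–Baylis–Hillman adduct comes from the benzodioxane aldehyde and methyl acrylate. The dioxane ring comes from 2,3-dihydroxy-5-methylbenzaldehyde and an (R)-epoxy tosylate made by Sharpless epoxidation of prenol.
- Ring order: dioxane ring (step 3), then benzene and cyclopentane (with the oxaborole) in step 14.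

Key step: step 14

Assumption: (DHQD)2PHAL is taken to deliver the alkynyl group in step 8 so as to give the (S) ester 14; if the opposite sense is found, the pseudo-enantiomeric (DHQ)2PHAL would be used.

**Route**

Step 1
Reactants: 1 3-methylbut-2-en-1-ol (prenol)
Product: 3 [(2R)-3,3-dimethyloxiran-2-yl]methyl 4-methylbenzenesulfonate, via epoxy alcohol 2 (not isolated)
Conditions: Ti(OiPr)4 (5 mol %), D-(−)-diisopropyl tartrate (7 mol %), t-BuOOH, 4 Å MS, CH2Cl2, −20 °C; then P(OMe)3; then TsCl, Et3N, DMAP (cat.), −10 °C
Reagents that add atoms: tert-butyl hydroperoxide, CC(C)(C)OO; 4-methylbenzenesulfonyl chloride, Cc1ccc(S(=O)(=O)Cl)cc1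
Why: Sharpless asymmetric epoxidation, in which the titanium–D-tartrate complex delivers oxygen to one face of the allylic alcohol and sets the (R) centre of 2; the volatile, water-soluble epoxy alcohol is trapped in situ as the tosylate.

Step 2
Reactants: 4 2-hydroxy-3-methoxy-5-methylbenzaldehyde
Product: 5 2,3-dihydroxy-5-methylbenzaldehyde
Conditions: BBr3, CH2Cl2, −78 → 0 °C; then H2O
Reagents that add atoms: none
Why: Lewis-acid cleavage of the aryl methyl ether (BBr3 demethylation); the aldehyde should be inert at low temperature.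

Step 3
Reactants: 5 2,3-dihydroxy-5-methylbenzaldehyde; 3 [(2R)-3,3-dimethyloxiran-2-yl]methyl 4-methylbenzenesulfonate
Product: 7 (3S)-3-(2-hydroxypropan-2-yl)-7-methyl-2,3-dihydro-1,4-benzodioxine-5-carbaldehyde, via epoxy ether phenoxide 6 (not isolated)
Conditions: NaH (2.05 equiv), DMSO, 20 °C; then 3 (1.05 equiv), 20 → 70 °C; H2O work-up
Reagents that add atoms: none
Why: Williamson etherification of the dianion, in which the 3-phenoxide (not chelated to the ortho aldehyde) is the more nucleophilic oxygen and displaces the primary tosylate, followed by 6-exo-tet opening of the epoxide at its secondary carbon by the 2-phenoxide with inversion (R epoxide gives the S dioxane carbon), base favouring this over 7-endo attack at the tertiary carbon.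

Step 4
Reactants: 7 (3S)-3-(2-hydroxypropan-2-yl)-7-methyl-2,3-dihydro-1,4-benzodioxine-5-carbaldehyde
Product: 8 (3S)-7-methyl-3-{2-[(triethylsilyl)oxy]propan-2-yl}-2,3-dihydro-1,4-benzodioxine-5-carbaldehyde
Conditions: TESOTf, 2,6-lutidine, CH2Cl2, −78 → 0 °C
Reagents that add atoms: triethylsilyl trifluoromethanesulfonate, CC[Si](CC)(CC)OS(=O)(=O)C(F)(F)F
Why: Silylation of the hindered tertiary alcohol with a silyl triflate; the TES ether protects this hydroxyl from DAST, the Grignard reagent and PBr3 and is removed with fluoride in step 12.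

Step 5
Reactants: 8 TES-protected benzodioxane aldehyde; 9 methyl acrylate
Product: 10 methyl 2-{hydroxy[(3S)-7-methyl-3-{2-[(triethylsilyl)oxy]propan-2-yl}-2,3-dihydro-1,4-benzodioxin-5-yl]methyl}prop-2-enoate (both carbinol epimers)
Conditions: methyl acrylate (5 equiv), DABCO (1 equiv), 1,4-dioxane/H2O 1:1, 20 °C, several days
Reagents that add atoms: none
Why: Morita–Baylis–Hillman reaction (DABCO adds to the acrylate and the ammonium enolate adds to the aldehyde); the carbinol centre forms as an epimer mixture, which does not matter because it is erased in step 8.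

Step 6
Reactants: 10 Morita–Baylis–Hillman alcohol
Product: 11 methyl 2-{fluoro[(3S)-7-methyl-3-{2-[(triethylsilyl)oxy]propan-2-yl}-2,3-dihydro-1,4-benzodioxin-5-yl]methyl}prop-2-enoate (both epimers)
Conditions: DAST, CH2Cl2, −78 °C
Reagents that add atoms: diethylaminosulfur trifluoride, CCN(CC)S(F)(F)F
Why: Deoxyfluorination of the benzylic-allylic alcohol gives the allylic fluoride used as leaving group in the amine-catalysed step; any transposed primary allylic fluoride is expected to enter the same allylammonium ion in step 8.

Step 7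
Reactants: 12 3-(trimethylsilyl)prop-2-yn-1-ol
Product: 13 tert-butyldimethyl{[3-(trimethylsilyl)prop-2-yn-1-yl]oxy}silane
Conditions: TBSCl, imidazole, CH2Cl2, 20 °C
Reagents that add atoms: tert-butyldimethylsilyl chloride, CC(C)(C)[Si](C)(C)Cl
Why: Standard silylation of a primary alcohol.

Step 8
Reactants: 11 Morita–Baylis–Hillman fluoride; 13 alkynylsilane
Product: 14 methyl (3S)-6-[(tert-butyldimethylsilyl)oxy]-2-methylidene-3-[(3S)-7-methyl-3-{2-[(triethylsilyl)oxy]propan-2-yl}-2,3-dihydro-1,4-benzodioxin-5-yl]hex-4-ynoate
Conditions: (DHQD)2PHAL (10 mol %), 13 (2 equiv), THF, 40 °C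
Reagents that add atoms: none
Why: Amine-catalysed allylic alkynylation (SN2'–SN2' sequence): the cinchona dimer displaces fluoride to give a chiral allylammonium ion pair, the fluoride activates the C–Si bond of 13, and the alkynyl group adds to the benzylic terminus on the face left open by the catalyst, so both epimers of 11 should converge on the (S) centre of 14 (the future indane C1) under catalyst control.

Step 9
Reactants: 14 enyne ester
Product: 15 (4R)-7-[(tert-butyldimethylsilyl)oxy]-2-methyl-3-methylidene-4-[(3S)-7-methyl-3-{2-[(triethylsilyl)oxy]propan-2-yl}-2,3-dihydro-1,4-benzodioxin-5-yl]hept-5-yn-2-ol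
Conditions: MeMgBr (3.5 equiv), CeCl3 (3.5 equiv), THF, −78 → 0 °C; aq. NH4Cl
Reagents that add atoms: methylmagnesium bromide, C[Mg]Br
Why: Double 1,2-addition of the methylcerium reagent to the ester gives the tertiary allylic alcohol; the weakly basic organocerium should neither remove the C1–H (flanked by aryl, alkynyl and alkenyl groups) nor add in conjugate fashion, and the R descriptor reflects only a change of CIP priorities.

Step 10
Reactants: 15 tertiary allylic alcohol
Product: 16 (4S)-3-(bromomethyl)-7-[(tert-butyldimethylsilyl)oxy]-2-methyl-4-[(3S)-7-methyl-3-{2-[(triethylsilyl)oxy]propan-2-yl}-2,3-dihydro-1,4-benzodioxin-5-yl]hept-2-en-5-yne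
Conditions: PBr3 (0.4 equiv), pyridine (0.1 equiv), Et2O, −30 → 0 °C
Reagents that add atoms: phosphorus tribromide, BrP(Br)Br
Why: Allylic transposition with bromide (SN2'-type displacement of the dibromophosphite at the CH2 terminus) gives the primary bromide with the tetrasubstituted isopropylidene alkene, the more stable allylic isomer; C1 is untouched and its descriptor changes only through CIP priorities.

Step 11
Reactants: 16 allylic bromide; 17 ethynyltrimethylsilane
Product: 18 silyl-protected diyne, Me3Si–C≡C–CH2–C(=CMe2)–CH(Ar)–C≡C–CH2OTBS with (R) methine and Ar = (3S)-7-methyl-3-{2-[(triethylsilyl)oxy]propan-2-yl}-2,3-dihydro-1,4-benzodioxin-5-yl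
Conditions: 17 (2 equiv), CuI (20 mol %), NaI (20 mol %), K2CO3 (1.5 equiv), DMF, 20 °C
Reagents that add atoms: none
Why: Copper-catalysed coupling of a terminal alkyne with an allylic bromide; the copper acetylide should substitute at the primary carbon (SN2) and not at the fully substituted CMe2 terminus, giving the skipped enyne.

Step 12
Reactants: 18 silyl-protected diyne
Product: 19 (4R)-4-[(3S)-3-(2-hydroxypropan-2-yl)-7-methyl-2,3-dihydro-1,4-benzodioxin-5-yl]-5-(propan-2-ylidene)octa-2,7-diyn-1-ol
Conditions: TBAF/AcOH (1:1, 4 equiv), THF, 0 → 20 °C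
Reagents that add atoms: none
Why: Fluoride-mediated desilylation should remove the alkynyl TMS, primary TBS and tertiary TES groups in one operation; the acetic acid buffer keeps the medium from isomerising the skipped enyne units.

Step 13
Reactants: 20 ethynylmagnesium bromide; 21 triisopropyl borate
Product: 23 diisopropyl ethynylboronate, via borate complex 22 (not isolated)
Conditions: THF/Et2O, −78 °C; then HCl (1 M in Et2O), −78 → 20 °C; distillation
Reagents that add atoms: none
Why: Addition of the alkynyl Grignard reagent to the borate gives the tetracoordinate borate, from which anhydrous HCl removes one isopropoxide to release the boronic ester.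

Step 14
Reactants: 19 diynol; 23 diisopropyl ethynylboronate
Product: 26 indane-fused 1-hydroxybenzoxaborole, via boron-tethered triyne 24 (not isolated), via isopropyl benzoxaborole ester 25 (not isolated)
Conditions: 23 (1.2 equiv), ClCH2CH2Cl, 20 °C, 1 h, volatiles removed; then Cp*RuCl(cod) (10 mol %), ClCH2CH2Cl (0.01 M, slow addition of 24), 20–40 °C; aqueous work-up
Reagents that add atoms: water, O
Why: Exchange of one isopropoxy group of 23 for the propargylic hydroxyl of 19 gives mixed boronate 24, in which the three alkynes are joined by a three-carbon tether and a C–O–B tether; oxidative cyclisation of two alkynes at the Cp*RuCl fragment gives a ruthenacyclopentadiene, the third alkyne inserts and reductive elimination releases the arene. The closest known reaction type is the ruthenium-catalysed [2+2+2] cyclotrimerisation of an alkynylboronate, a propargylic alcohol and a further alkyne held by a temporary boron–oxygen tether, run here fully intramolecularly on a triyne. The benzene ring closes by the cycloaddition itself (bonds C3a–C7a, C4–C5, C6–C7), the cyclopentane closes as an annulated five-membered ring when C3a–C7a forms across the carbon tether, and the oxaborole closes when C6–C7 forms across the boronate tether. No stereocentre is created; C1 takes part in no bond change and should keep its configuration, its descriptor changing from R to S only because the former alkynyl carbon becomes the higher-ranked aromatic C7a. The step needs regioselectivity (boron on C6 beside the CH2O-bearing C7) and chemoselectivity for the tethered ethynyl group over free 23 or a second diyne; the B–O tether fixes the first, preforming 24 and adding it slowly at high dilution should secure the second, and the tetrasubstituted alkene is too hindered to bind.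

Step 15
Reactants: 26 indane-fused benzoxaborole
Product: 27 salicyl alcohol (C6–OH, C7–CH2OH), (S) at C1
Conditions: 30 % H2O2, 1 M NaOH, THF, 0 → 20 °C
Reagents that add atoms: hydrogen peroxide, OO
Why: Oxidation of the aryl–boron bond by alkaline peroxide (1,2-aryl shift from boron to oxygen, then hydrolysis) gives the C6 phenol and frees the C7 hydroxymethyl group; the hindered, unactivated tetrasubstituted alkene should not be attacked by hydroperoxide anion.

Step 16
Reactants: 27 salicyl alcohol
Product: 28 diaporindene H
Conditions: MnO2 (activated, 15 equiv), CH2Cl2, 20 °C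
Reagents that add atoms: none
Why: MnO2 oxidation of a benzylic alcohol to the salicylaldehyde, which is stabilised by its hydrogen bond to the phenol; the tertiary alcohol cannot react and the two stereocentres are not involved.

**Compound list**

1 | 3-methylbut-2-en-1-ol (prenol) | CC(C)=CCO | starting material
2 | [(2R)-3,3-dimethyloxiran-2-yl]methanol | CC1(C)O[C@@H]1CO | intermediate
3 | [(2R)-3,3-dimethyloxiran-2-yl]methyl 4-methylbenzenesulfonate | CC1(C)O[C@@H]1COS(=O)(=O)c1ccc(C)cc1 | intermediate
4 | 2-hydroxy-3-methoxy-5-methylbenzaldehyde | COc1cc(C)cc(C=O)c1O | starting material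
5 | 2,3-dihydroxy-5-methylbenzaldehyde | Cc1cc(O)c(O)c(C=O)c1 | intermediate
6 | 3-{[(2R)-3,3-dimethyloxiran-2-yl]methoxy}-2-hydroxy-5-methylbenzaldehyde (present as its sodium phenoxide) | CC1(C)O[C@@H]1COc1cc(C)cc(C=O)c1O | intermediate
7 | (3S)-3-(2-hydroxypropan-2-yl)-7-methyl-2,3-dihydro-1,4-benzodioxine-5-carbaldehyde | O=Cc1cc(C)cc2c1O[C@H](C(C)(C)O)CO2 | intermediate
8 | (3S)-7-methyl-3-{2-[(triethylsilyl)oxy]propan-2-yl}-2,3-dihydro-1,4-benzodioxine-5-carbaldehyde | O=Cc1cc(C)cc2c1O[C@H](C(C)(C)O[Si](CC)(CC)CC)CO2 | intermediate
9 | methyl acrylate | C=CC(=O)OC | starting material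
10 | Morita–Baylis–Hillman alcohol, ArCH(OH)C(=CH2)CO2Me, both carbinol epimers, dioxane carbon (S) | C=C(C(=O)OC)C(O)c1cc(C)cc2c1O[C@H](C(C)(C)O[Si](CC)(CC)CC)CO2 | intermediate
11 | Morita–Baylis–Hillman fluoride, ArCHFC(=CH2)CO2Me, both epimers, dioxane carbon (S) | C=C(C(=O)OC)C(F)c1cc(C)cc2c1O[C@H](C(C)(C)O[Si](CC)(CC)CC)CO2 | intermediate
12 | 3-(trimethylsilyl)prop-2-yn-1-ol | C[Si](C)(C)C#CCO | starting material
13 | tert-butyldimethyl{[3-(trimethylsilyl)prop-2-yn-1-yl]oxy}silane | C[Si](C)(C)C#CCO[Si](C)(C)C(C)(C)C | intermediate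
14 | methyl (3S)-6-[(tert-butyldimethylsilyl)oxy]-2-methylidene-3-aryl-hex-4-ynoate, aryl = (3S)-7-methyl-3-{2-[(triethylsilyl)oxy]propan-2-yl}-2,3-dihydro-1,4-benzodioxin-5-yl | C=C(C(=O)OC)[C@@H](C#CCO[Si](C)(C)C(C)(C)C)c1cc(C)cc2c1O[C@H](C(C)(C)O[Si](CC)(CC)CC)CO2 | intermediate
15 | (4R)-7-[(tert-butyldimethylsilyl)oxy]-2-methyl-3-methylidene-4-aryl-hept-5-yn-2-ol (same aryl group) | C=C(C(C)(C)O)[C@@H](C#CCO[Si](C)(C)C(C)(C)C)c1cc(C)cc2c1O[C@H](C(C)(C)O[Si](CC)(CC)CC)CO2 | intermediate
16 | (4S)-3-(bromomethyl)-7-[(tert-butyldimethylsilyl)oxy]-2-methyl-4-aryl-hept-2-en-5-yne (same aryl group) | CC(C)=C(CBr)[C@@H](C#CCO[Si](C)(C)C(C)(C)C)c1cc(C)cc2c1O[C@H](C(C)(C)O[Si](CC)(CC)CC)CO2 | intermediate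
17 | ethynyltrimethylsilane | C#C[Si](C)(C)C | starting material
18 | silyl-protected diyne, Me3Si–C≡C–CH2–C(=CMe2)–CH(Ar)–C≡C–CH2OTBS, (R) methine, dioxane carbon (S) | CC(C)=C(CC#C[Si](C)(C)C)[C@@H](C#CCO[Si](C)(C)C(C)(C)C)c1cc(C)cc2c1O[C@H](C(C)(C)O[Si](CC)(CC)CC)CO2 | intermediate
19 | (4R)-4-[(3S)-3-(2-hydroxypropan-2-yl)-7-methyl-2,3-dihydro-1,4-benzodioxin-5-yl]-5-(propan-2-ylidene)octa-2,7-diyn-1-ol | C#CCC(=C(C)C)[C@@H](C#CCO)c1cc(C)cc2c1O[C@H](C(C)(C)O)CO2 | intermediate
20 | ethynylmagnesium bromide | C#C[Mg]Br | starting material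
21 | triisopropyl borate | CC(C)OB(OC(C)C)OC(C)C | starting material
22 | bromomagnesium ethynyl(triisopropoxy)borate | C#C[B-](OC(C)C)(OC(C)C)OC(C)C.[Mg+]Br | intermediate
23 | diisopropyl ethynylboronate | C#CB(OC(C)C)OC(C)C | intermediate
24 | boron-tethered triyne, the isopropyl ethynylboronate ester of the primary hydroxyl of 19 | C#CCC(=C(C)C)[C@@H](C#CCOB(OC(C)C)C#C)c1cc(C)cc2c1O[C@H](C(C)(C)O)CO2 | intermediate
25 | isopropyl ester of benzoxaborole 26 (B–O-iPr) | CC(C)=C1Cc2ccc3c(COB3OC(C)C)c2[C@H]1c1cc(C)cc2c1O[C@H](C(C)(C)O)CO2 | intermediate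
26 | indane-fused 1-hydroxybenzoxaborole (C6–B(OH)–O–CH2–C7), (S) at C1, (S) at the dioxane carbon | CC(C)=C1Cc2ccc3c(COB3O)c2[C@H]1c1cc(C)cc2c1O[C@H](C(C)(C)O)CO2 | intermediate
27 | salicyl alcohol: indane with C6–OH and C7–CH2OH, (S) at C1, (S) at the dioxane carbon | CC(C)=C1Cc2ccc(O)c(CO)c2[C@H]1c1cc(C)cc2c1O[C@H](C(C)(C)O)CO2 | intermediate
28 | diaporindene H, (3S)-5-hydroxy-3-[(3S)-3-(2-hydroxypropan-2-yl)-7-methyl-2,3-dihydro-1,4-benzodioxin-5-yl]-2-(propan-2-ylidene)-2,3-dihydro-1H-indene-4-carbaldehyde | CC(C)=C1Cc2ccc(O)c(C=O)c2[C@H]1c1cc(C)cc2c1O[C@H](C(C)(C)O)CO2 | target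

**Step count**

Total: 16 steps. Longest linear sequence: 13 steps (steps 1, 3, 4, 5, 6, 8, 9, 10, 11, 12, 14, 15, 16; the same length counted from 4 through step 2).

**Steps most likely to fail**

1. Step 14. Exchange at boron may be incomplete, so that free 23 or a second diyne is taken up intermolecularly (wrong placement of boron, oligomers), and metal hydride species could move the exocyclic alkene into the ring with loss of the C1 centre. The fallback sets out from diynol 19 and keeps the alkyne cyclotrimerisation but gives up the boron tether. Acetylene gas (1 atm, RhCl(PPh3)3, toluene/EtOH, 60 °C) serves as the third alkyne and should give the C6-unsubstituted 7-(hydroxymethyl)indane F1. The C6 oxygen is then brought in by hydroxyl-directed C–H silylation: Et2SiH2 with [Ir(cod)OMe]2 in THF converts the benzylic alcohol into the diethyl(hydrido)silyl ether F2 (not isolated). With the same iridium catalyst, 1,10-phenanthroline and norbornene as hydrogen acceptor, this should close onto C6, the only free position beside C7, as the benzoxasilole F3. Any silyl ether formed at the tertiary hydroxyl is cleaved in the following step. Tamao–Fleming oxidation (H2O2, KHCO3, THF/MeOH) gives salicyl alcohol 27, where the route is rejoined.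

2. Step 8. Facial selectivity in the attack of the alkynyl group on the allylammonium ion may be poor, because the aryl group carries an ortho oxygen substituent with a bulky side chain. The fallback sets out from fluoride 11 and gives up catalyst control. With achiral DABCO (20 mol %, THF, 40 °C) and alkynylsilane 13, the same silicon-assisted alkynylation should give 14 together with its C1 epimer F4. Because the dioxane carbon is already fixed, the two are diastereomers and would be separated by preparative HPLC, and the route is rejoined at 14.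

3. Step 10. The activated tertiary allylic alcohol may ionise, so that the allyl cation closes onto the electron-rich benzodioxane ring (Friedel–Crafts), and HBr may strip the silyl ethers. The fallback sets out from alcohol 15 and avoids the bromide altogether. Esterification with 3-(trimethylsilyl)propiolic acid (DCC, DMAP, CH2Cl2) gives the tertiary allylic alkynoate F5. Pd(PPh3)4 (zerovalent palladium, toluene, 75 °C) should then ionise the ester to a π-allylpalladium alkynoate, which loses CO2 and couples the alkynyl group at the less substituted CH2 terminus. This decarboxylative allyl–alkynyl coupling gives diyne 18 directly, where the route is rejoined (steps 10 and 11 are both replaced).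

**Further compounds**

F1 | step 14 | C6-unsubstituted 7-(hydroxymethyl)indane, (S) at C1 | CC(C)=C1Cc2cccc(CO)c2[C@H]1c1cc(C)cc2c1O[C@H](C(C)(C)O)CO2
F2 | step 14 | diethyl(hydrido)silyl ether of F1 | CC(C)=C1Cc2cccc(CO[SiH](CC)CC)c2[C@H]1c1cc(C)cc2c1O[C@H](C(C)(C)O)CO2
F3 | step 14 | indane-fused 1,1-diethylbenzoxasilole (C6–SiEt2–O–CH2–C7) | CC(C)=C1Cc2ccc3c(CO[Si]3(CC)CC)c2[C@H]1c1cc(C)cc2c1O[C@H](C(C)(C)O)CO2
F4 | step 8 | C1 epimer of 14, (3R) ester | C=C(C(=O)OC)[C@H](C#CCO[Si](C)(C)C(C)(C)C)c1cc(C)cc2c1O[C@H](C(C)(C)O[Si](CC)(CC)CC)CO2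
F5 | step 10 | 3-(trimethylsilyl)propiolate ester of tertiary allylic alcohol 15 | C=C(C(C)(C)OC(=O)C#C[Si](C)(C)C)[C@@H](C#CCO[Si](C)(C)C(C)(C)C)c1cc(C)cc2c1O[C@H](C(C)(C)O[Si](CC)(CC)CC)CO2
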